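The runs stem from a simulated flask with made-up constants; scatter was added.

I started from the reagent.

| flask | substrate | reagent | capture agent | remark | time |
|---|---|---|---|---|---|
| south-west | 0.024 M | 0.0306 M | 0.85 mM | run made earlier |  |
| north-east | 0.037 M | 0.0306 M | 0.85 mM | run made earlier |  |
| flask | 0.017 M | 0.0306 M | 0.850 mM |  | 12 h |

- south-west (time / h: side product / %, target / %): 1.00: 11.6, 91.1; 2.00: 10.3, 90.3; 3.00: 8.9, 89.1; 6.00: 10.2, 88.7; 12.0: 12.4, 90.2
- north-east (time / h: side product / %, target / %): 1.00: 8.4, 72.4; 2.00: 10.0, 74.0; 3.00: 9.6, 73.3; 6.00: 7.5, 74.4; 12.0: 9.7, 75.1

(scatter of a reading: 1 percentage point)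

1. ratio of side product to target at 15 s
2. ratio of side product to target at 12 min
3. ratio of side product to target at 12 h
4. which of side product and target there is more of at 12 h



1. Over all its readings, the south-west run gave a ratio of side product to target of 0.119, a reading that carries the scatter. In the north-east run, target plus side product came to 30.7 mM against 0.0306 M of reagent charged, so I counted one reagent per product, with reagent as the limiting reagent there. I did not carry that run's ratio over, since 6.33 mM of its substrate stood in neither product, whereas the south-west run and the flask were each charged with more reagent than substrate.

2. For my bound from above I supposed that reagent changed nothing, so the flask would repeat 0.119.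

3. For the bound from below I wagered that the side product's route leaves substrate without reagent, so that the ratio falls as 1/c(reagent). I defined s, the selectivity factor, as the ratio times the mean c(reagent) over the run. In the south-west run that mean was 18.6 mM, which made s 2.21 mM. Holding the flask at its full 0.0306 M gave 0.0722.

4. The mean c(reagent) in the flask was 22.1 mM, higher than in the south-west run, so s gave 0.100. To check the error of using a mean, I averaged 1/c(reagent) along both straight falls instead, which gave 0.0887. I committed to that range at 12 h and gave no figure for times before the first reading.

5. The forecast gave 0.12, 0.12 and 0.12, with target ahead, on the ground that the ratio “looks independent of concentration”. Its last value lay above my range.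

The flask gave 0.0150 at 15 s, 0.0927 at 12 min and 0.0927 at 12 h, the last inside my range, with 91.2% target against 8.45% side product.

    substrate + reagent → target (k = 0.920 /M/s)
    intermediate D + capture agent → trapped intermediate (k = 0.410 /M/s)
    intermediate B ⇌ intermediate C (K = 0.490, k = 2.40 × 10⁻⁴ /s)
    reagent + intermediate A → intermediate B (k = 0.0450 /M/s)
    reagent + intermediate A → side product (k = 1.10 /M/s)
    substrate → intermediate A (k = 0.00190 /s)
    intermediate B ⇌ intermediate D (K = 0.340, k = 0.00160 /s)

The neighbouring flask, charged with 0.010 M of substrate, had a mean c(reagent) of 25.6 mM, so s gave 0.0863 and the check along the curve gave 0.0736; that flask gave 0.0779.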